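**Plan**

- Retrosynthesis (1-benzoxepine locants O1, C2–C5, C5a, C6–C9, C9a): cut the C4 angelate ester first, then the aryl ether bond O1–C9a of the oxepine ring, then C2–C3 (aldol), the exocyclic C5=CH2 bond (Mannich methylenation) and C5–C5a (cross-coupling), back to 2-methylresorcinol.
- Forward: the bis(methoxymethyl) ether of 2-methylresorcinol is borylated at the future C5a, coupled with chloroacetone, brominated at the future C9a and methylenated. An aldol with a silyloxy aldehyde, a syn reduction and C4 silylation complete the open chain. The oxepine ring, the only ring made, closes last at O1–C9a, followed by desilylation, angeloylation and acetal removal.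
- Stereochemistry: C2 (S) comes from a (+)-Ipc2BCl aldol; C4 (R) comes from a Narasaka–Prasad syn reduction relayed from C2; the ring closure breaks no bond at either centre.
- Enabling feature: in the 5-substituted 2-methylresorcinol ring the positions that become C9a and C6 are equivalent, so one bromination marks C9a, and the C2 hydroxyl of the syn-1,3-diol chain on C5a can reach that carbon to close the seven-membered ring.

Key step: step 11

Assumption: (+)-Ipc2BCl (from (−)-α-pinene) is taken to direct the methyl ketone enolate to the Si face of the silyloxy aldehyde, as it does with less hindered aldehydes, which gives the (S) carbinol; the quaternary α-carbon of the aldehyde is assumed not to reverse this sense.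

**Route**

Step 1
Reactants: 1 2-methylresorcinol
Product: 2 1,3-bis(methoxymethoxy)-2-methylbenzene
Conditions: MOMCl, i-Pr2NEt, CH2Cl2, 0 °C to rt
Reagents that add atoms: chloromethyl methyl ether, COCCl
Why: Williamson-type O-alkylation of both phenols should give acetal ethers that tolerate borylation, cross-coupling, boron and hydride reagents, carbonate base and fluoride.

Step 2
Reactants: 2 1,3-bis(methoxymethoxy)-2-methylbenzene
Product: 3 2-[3,5-bis(methoxymethoxy)-4-methylphenyl]-4,4,5,5-tetramethyl-1,3,2-dioxaborolane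
Conditions: [Ir(OMe)(cod)]2 (cat.), 4,4'-di-tert-butyl-2,2'-bipyridine, B2pin2 (1.0 equiv), THF, 80 °C
Reagents that add atoms: bis(pinacolato)diboron, CC1(C)OB(OC1(C)C)B1OC(C)(C)C(C)(C)O1
Why: Iridium-catalysed aromatic C–H borylation is sterically governed and should attack the only C–H without an ortho substituent, the position para to the methyl group (future C5a).

Step 3
Reactants: 3 2-[3,5-bis(methoxymethoxy)-4-methylphenyl]-4,4,5,5-tetramethyl-1,3,2-dioxaborolane; 4 chloroacetone
Product: 5 1-[3,5-bis(methoxymethoxy)-4-methylphenyl]propan-2-one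
Conditions: Pd(OAc)2 (cat.), SPhos, K3PO4, THF–H2O, 60 °C, slow addition of 4
Reagents that add atoms: none
Why: Suzuki–Miyaura-type coupling of an aryl boronate with an α-chloro ketone (oxidative addition of the activated C–Cl bond, transmetalation, reductive elimination) should give the arylacetone and form C5–C5a.

Step 4
Reactants: 5 1-[3,5-bis(methoxymethoxy)-4-methylphenyl]propan-2-one
Product: 6 1-[2-bromo-3,5-bis(methoxymethoxy)-4-methylphenyl]propan-2-one
Conditions: NBS (1.0 equiv), MeCN, 0 °C, dark
Reagents that add atoms: N-bromosuccinimide, O=C1CCC(=O)N1Br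
Why: Electrophilic aromatic bromination of the strongly activated ring; the two free positions are equivalent by symmetry (each ortho to one and para to the other acetal oxygen), so monobromination should give a single product and mark the future C9a.

Step 5
Reactants: 6 1-[2-bromo-3,5-bis(methoxymethoxy)-4-methylphenyl]propan-2-one
Product: 8 3-[2-bromo-3,5-bis(methoxymethoxy)-4-methylphenyl]but-3-en-2-one, via Mannich base 7 (not isolated)
Conditions: CH2(NMe2)2, Ac2O, DMF, rt to 60 °C; product kept cold and used promptly
Reagents that add atoms: N,N,N',N'-tetramethylmethanediamine, CN(C)CN(C)C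
Why: Mannich α-methylenation, in which the iminium acetate formed from the aminal and Ac2O is attacked at the more acidic benzylic enol position and the β-amino ketone loses dimethylamine, should give the α-aryl enone and leave the methyl group as the only enolisable site.

Step 6
Reactants: 9 methyl 2-hydroxyisobutyrate
Product: 10 methyl 2-(tert-butyldimethylsilyloxy)-2-methylpropanoate
Conditions: TBSOTf, 2,6-lutidine, CH2Cl2, 0 °C
Reagents that add atoms: tert-butyldimethylsilyl triflate, CC(C)(C)[Si](C)(C)OS(=O)(=O)C(F)(F)F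
Why: Silylation of the tertiary alcohol with the silyl triflate; the tert-butyldimethylsilyl ether is preferred to a triethylsilyl ether because it is far slower to migrate to a neighbouring oxygen under the basic ring closure.

Step 7
Reactants: 10 methyl 2-(tert-butyldimethylsilyloxy)-2-methylpropanoate
Product: 12 2-(tert-butyldimethylsilyloxy)-2-methylpropanal, via aluminium hemiacetal 11 (not isolated)
Conditions: i-Bu2AlH (1.1 equiv), CH2Cl2, −78 °C; aq. potassium sodium tartrate
Reagents that add atoms: none
Why: Partial ester reduction; the tetrahedral aluminium hemiacetal of this α-silyloxy ester is stable at −78 °C and should release the aldehyde only on work-up.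

Step 8
Reactants: 8 3-[2-bromo-3,5-bis(methoxymethoxy)-4-methylphenyl]but-3-en-2-one; 12 2-(tert-butyldimethylsilyloxy)-2-methylpropanal
Product: 15 (5S)-2-[2-bromo-3,5-bis(methoxymethoxy)-4-methylphenyl]-6-(tert-butyldimethylsilyloxy)-5-hydroxy-6-methylhept-1-en-3-one, via enol borinate 13 (not isolated), via boron aldolate 14 (not isolated)
Conditions: (+)-Ipc2BCl, Et3N, Et2O, 0 °C; then 12, −78 to −20 °C; H2O2, MeOH, pH 7 buffer, 0 °C; crude product taken on directly
Reagents that add atoms: none
Why: Ipc2BCl-mediated boron aldol reaction, in which the methyl group is the only enolisable position and the enol diisopinocampheylborinate adds to the Si face of the aldehyde through a cyclic boron transition state, should set the (S) carbinol centre (future C2).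

Step 9
Reactants: 15 (5S)-2-[2-bromo-3,5-bis(methoxymethoxy)-4-methylphenyl]-6-(tert-butyldimethylsilyloxy)-5-hydroxy-6-methylhept-1-en-3-one
Product: 17 (3R,5S)-2-[2-bromo-3,5-bis(methoxymethoxy)-4-methylphenyl]-6-(tert-butyldimethylsilyloxy)-6-methylhept-1-ene-3,5-diol, via diethylboron chelate 16 (not isolated)
Conditions: Et2BOMe, THF–MeOH (4:1), −78 °C; NaBH4; AcOH, then MeOH co-evaporation
Reagents that add atoms: none
Why: Narasaka–Prasad reduction, in which the diethylboron chelate holds hydroxyl and ketone in a half-chair and external hydride adds axially, should give the syn-1,3-diol and so set the future C4 as (R) from the existing centre, with the chelate-activated carbonyl at −78 °C favouring 1,2- over 1,4-reduction of the enone.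

Step 10
Reactants: 17 (3R,5S)-2-[2-bromo-3,5-bis(methoxymethoxy)-4-methylphenyl]-6-(tert-butyldimethylsilyloxy)-6-methylhept-1-ene-3,5-diol
Product: 18 (3S,5R)-6-[2-bromo-3,5-bis(methoxymethoxy)-4-methylphenyl]-2,5-bis(tert-butyldimethylsilyloxy)-2-methylhept-6-en-3-ol
Conditions: TBSCl (1.1 equiv), imidazole, DMF, 0 °C to rt
Reagents that add atoms: tert-butyldimethylsilyl chloride, CC(C)(C)[Si](C)(C)Cl
Why: Sterically controlled silylation, in which the allylic hydroxyl reacts while the hydroxyl next to the quaternary silyloxy carbon is too hindered for TBSCl–imidazole, should leave only the future C2 hydroxyl free.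

Step 11
Reactants: 18 (3S,5R)-6-[2-bromo-3,5-bis(methoxymethoxy)-4-methylphenyl]-2,5-bis(tert-butyldimethylsilyloxy)-2-methylhept-6-en-3-ol
Product: 19 (2S,4R)-4-(tert-butyldimethylsilyloxy)-2-[2-(tert-butyldimethylsilyloxy)propan-2-yl]-7,9-bis(methoxymethoxy)-8-methyl-5-methylidene-2,3,4,5-tetrahydro-1-benzoxepine
Conditions: Pd(OAc)2 (5 mol %), 2-(di-tert-butylphosphino)-1,1'-binaphthyl (6 mol %), Cs2CO3 (1.5 equiv), toluene, 80 °C
Reagents that add atoms: none
Why: Zerovalent palladium formed from Pd(OAc)2 and the phosphine inserts into the C9a–Br bond, the C2 hydroxyl binds divalent palladium and is deprotonated by Cs2CO3, and C–O reductive elimination from the aryl(alkoxo)palladium species forms O1–C9a. The closest known reaction type is the palladium-catalysed intramolecular etherification of aryl bromides with secondary alcohols, documented for five-, six- and seven-membered cyclic aryl ethers. The oxepine ring closes in exo fashion by ipso substitution at the aromatic carbon, through an eight-membered oxapalladacycle that contracts to the seven-membered ring on reductive elimination. No stereocentre is created, and C2 keeps its configuration because only its O–H bond is broken. The step needs chemoselectivity among three oxygens and suppression of β-hydride loss: both other oxygens carry tert-butyldimethylsilyl groups, so the five-membered closure from the C4 oxygen is excluded, the weak insoluble carbonate keeps free alkoxide and hence silyl migration low, and the bulky di-tert-butyl biaryl phosphine together with the two ortho substituents on the aryl group should speed reductive elimination over β-hydride elimination.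

Step 12
Reactants: 19 (2S,4R)-4-(tert-butyldimethylsilyloxy)-2-[2-(tert-butyldimethylsilyloxy)propan-2-yl]-7,9-bis(methoxymethoxy)-8-methyl-5-methylidene-2,3,4,5-tetrahydro-1-benzoxepine
Product: 20 (2S,4R)-2-(2-hydroxypropan-2-yl)-7,9-bis(methoxymethoxy)-8-methyl-5-methylidene-2,3,4,5-tetrahydro-1-benzoxepin-4-ol
Conditions: Bu4NF, THF, rt to 50 °C
Reagents that add atoms: none
Why: Fluoride-induced desilylation should free the C4 hydroxyl and the tertiary alcohol, while the aryl acetal ethers, the alkene and the ring ether are inert to fluoride.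

Step 13
Reactants: 20 (2S,4R)-2-(2-hydroxypropan-2-yl)-7,9-bis(methoxymethoxy)-8-methyl-5-methylidene-2,3,4,5-tetrahydro-1-benzoxepin-4-ol; 21 angelic acid
Product: 23 (2S,4R)-2-(2-hydroxypropan-2-yl)-7,9-bis(methoxymethoxy)-8-methyl-5-methylidene-2,3,4,5-tetrahydro-1-benzoxepin-4-yl (2Z)-2-methylbut-2-enoate, via mixed anhydride 22 (not isolated)
Conditions: 21, 2,4,6-Cl3C6H2COCl, Et3N, toluene, rt; then 20, 80 °C (no DMAP)
Reagents that add atoms: none
Why: Yamaguchi esterification, in which the mixed anhydride acylates the secondary allylic hydroxyl under nucleophile-free conditions that preserve the (Z) geometry of angelates, should leave the hindered tertiary alcohol untouched.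

Step 14
Reactants: 23 (2S,4R)-2-(2-hydroxypropan-2-yl)-7,9-bis(methoxymethoxy)-8-methyl-5-methylidene-2,3,4,5-tetrahydro-1-benzoxepin-4-yl (2Z)-2-methylbut-2-enoate
Product: 25 (2S,4R)-7,9-dihydroxy-2-(2-hydroxypropan-2-yl)-8-methyl-5-methylidene-2,3,4,5-tetrahydro-1-benzoxepin-4-yl (2Z)-2-methylbut-2-enoate, via tris(trimethylsilyl) ether 24 (not isolated)
Conditions: TMSOTf, 2,2'-bipyridyl, CH3CN, 0 °C to rt; then H2O, citric acid, rt
Reagents that add atoms: none
Why: Silyl triflate–bipyridyl cleavage of aryl methoxymethyl ethers, which passes the methoxymethyl group to the pyridine nitrogen and the aryl oxygen to silicon without free protic acid, should release both phenols (and the transiently silylated tertiary alcohol) on mild hydrolysis while sparing the allylic angelate, the styrene-type alkene and the nucleophilic C6 position.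

**Compound list**

1 | 2-methylresorcinol | Cc1c(O)cccc1O | starting material
2 | 1,3-bis(methoxymethoxy)-2-methylbenzene | COCOc1cccc(OCOC)c1C | intermediate
3 | 2-[3,5-bis(methoxymethoxy)-4-methylphenyl]-4,4,5,5-tetramethyl-1,3,2-dioxaborolane | COCOc1cc(B2OC(C)(C)C(C)(C)O2)cc(OCOC)c1C | intermediate
4 | chloroacetone | CC(=O)CCl | starting material
5 | 1-[3,5-bis(methoxymethoxy)-4-methylphenyl]propan-2-one | CC(=O)Cc1cc(OCOC)c(C)c(OCOC)c1 | intermediate
6 | 1-[2-bromo-3,5-bis(methoxymethoxy)-4-methylphenyl]propan-2-one | CC(=O)Cc1cc(OCOC)c(C)c(OCOC)c1Br | intermediate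
7 | 3-[2-bromo-3,5-bis(methoxymethoxy)-4-methylphenyl]-4-(dimethylamino)butan-2-one (racemic Mannich base, not isolated) | CC(=O)C(CN(C)C)c1cc(OCOC)c(C)c(OCOC)c1Br | intermediate
8 | 3-[2-bromo-3,5-bis(methoxymethoxy)-4-methylphenyl]but-3-en-2-one | CC(=O)C(=C)c1cc(OCOC)c(C)c(OCOC)c1Br | intermediate
9 | methyl 2-hydroxyisobutyrate | COC(=O)C(C)(C)O | starting material
10 | methyl 2-(tert-butyldimethylsilyloxy)-2-methylpropanoate | COC(=O)C(C)(C)O[Si](C)(C)C(C)(C)C | intermediate
11 | diisobutyl[1-methoxy-2-methyl-2-(tert-butyldimethylsilyloxy)propoxy]aluminium (aluminium hemiacetal, not isolated) | COC(O[Al](CC(C)C)CC(C)C)C(C)(C)O[Si](C)(C)C(C)(C)C | intermediate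
12 | 2-(tert-butyldimethylsilyloxy)-2-methylpropanal | CC(C)(C=O)O[Si](C)(C)C(C)(C)C | intermediate
13 | enol bis(isopinocampheyl)borinate of 8, Ipc groups as in (+)-Ipc2BCl (not isolated) | C=C(OB([C@H]1C[C@H]2C[C@H](C2(C)C)[C@@H]1C)[C@H]1C[C@H]2C[C@H](C2(C)C)[C@@H]1C)C(=C)c1cc(OCOC)c(C)c(OCOC)c1Br | intermediate
14 | bis(isopinocampheyl)boron aldolate of 15 (not isolated) | C=C(c1cc(OCOC)c(C)c(OCOC)c1Br)C(=O)C[C@H](OB([C@H]1C[C@H]2C[C@H](C2(C)C)[C@@H]1C)[C@H]1C[C@H]2C[C@H](C2(C)C)[C@@H]1C)C(C)(C)O[Si](C)(C)C(C)(C)C | intermediate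
15 | (5S)-2-[2-bromo-3,5-bis(methoxymethoxy)-4-methylphenyl]-6-(tert-butyldimethylsilyloxy)-5-hydroxy-6-methylhept-1-en-3-one | C=C(c1cc(OCOC)c(C)c(OCOC)c1Br)C(=O)C[C@H](O)C(C)(C)O[Si](C)(C)C(C)(C)C | intermediate
16 | O-diethylboryl chelate of 15 (not isolated) | C=C(c1cc(OCOC)c(C)c(OCOC)c1Br)C(=O)C[C@H](OB(CC)CC)C(C)(C)O[Si](C)(C)C(C)(C)C | intermediate
17 | (3R,5S)-2-[2-bromo-3,5-bis(methoxymethoxy)-4-methylphenyl]-6-(tert-butyldimethylsilyloxy)-6-methylhept-1-ene-3,5-diol | C=C(c1cc(OCOC)c(C)c(OCOC)c1Br)[C@H](O)C[C@H](O)C(C)(C)O[Si](C)(C)C(C)(C)C | intermediate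
18 | (3S,5R)-6-[2-bromo-3,5-bis(methoxymethoxy)-4-methylphenyl]-2,5-bis(tert-butyldimethylsilyloxy)-2-methylhept-6-en-3-ol | C=C(c1cc(OCOC)c(C)c(OCOC)c1Br)[C@H](O[Si](C)(C)C(C)(C)C)C[C@H](O)C(C)(C)O[Si](C)(C)C(C)(C)C | intermediate
19 | (2S,4R)-4-(tert-butyldimethylsilyloxy)-2-[2-(tert-butyldimethylsilyloxy)propan-2-yl]-7,9-bis(methoxymethoxy)-8-methyl-5-methylidene-2,3,4,5-tetrahydro-1-benzoxepine | C=C1c2cc(OCOC)c(C)c(OCOC)c2O[C@H](C(C)(C)O[Si](C)(C)C(C)(C)C)C[C@H]1O[Si](C)(C)C(C)(C)C | intermediate
20 | (2S,4R)-2-(2-hydroxypropan-2-yl)-7,9-bis(methoxymethoxy)-8-methyl-5-methylidene-2,3,4,5-tetrahydro-1-benzoxepin-4-ol | C=C1c2cc(OCOC)c(C)c(OCOC)c2O[C@H](C(C)(C)O)C[C@H]1O | intermediate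
21 | angelic acid | C/C=C(/C)C(=O)O | starting material
22 | (2Z)-2-methylbut-2-enoic 2,4,6-trichlorobenzoic anhydride (not isolated) | C/C=C(/C)C(=O)OC(=O)c1c(Cl)cc(Cl)cc1Cl | intermediate
23 | (2S,4R)-2-(2-hydroxypropan-2-yl)-7,9-bis(methoxymethoxy)-8-methyl-5-methylidene-2,3,4,5-tetrahydro-1-benzoxepin-4-yl (2Z)-2-methylbut-2-enoate | C=C1c2cc(OCOC)c(C)c(OCOC)c2O[C@H](C(C)(C)O)C[C@H]1OC(=O)/C(C)=C\C | intermediate
24 | (2S,4R)-8-methyl-5-methylidene-7,9-bis(trimethylsilyloxy)-2-[2-(trimethylsilyloxy)propan-2-yl]-2,3,4,5-tetrahydro-1-benzoxepin-4-yl (2Z)-2-methylbut-2-enoate (not isolated) | C=C1c2cc(O[Si](C)(C)C)c(C)c(O[Si](C)(C)C)c2O[C@H](C(C)(C)O[Si](C)(C)C)C[C@H]1OC(=O)/C(C)=C\C | intermediate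
25 | (2S,4R)-7,9-dihydroxy-2-(2-hydroxypropan-2-yl)-8-methyl-5-methylidene-2,3,4,5-tetrahydro-1-benzoxepin-4-yl (2Z)-2-methylbut-2-enoate | C=C1c2cc(O)c(C)c(O)c2O[C@H](C(C)(C)O)C[C@H]1OC(=O)/C(C)=C\C | target

**Step count and risks**

Total step count: 14. Longest linear sequence: 12 steps (1 to 25 through steps 1–5 and 8–14); aldehyde 12 is made in 2 further steps.

Steps most likely to fail:

Step 11. Oxidative addition into the doubly ortho-substituted, electron-rich C–Br bond may be slow. The palladium alkoxide may lose a β-hydride faster than it reductively eliminates, which would oxidise C2 and debrominate the ring. Base-driven silyl migration from the C4 oxygen to the C2 oxygen would divert closure to the five-membered ring. The fallback leaves palladium for a copper-mediated Ullmann closure on the more reactive iodide, since copper alkoxides are far less prone to β-hydride loss. It sets out from 18: aromatic Finkelstein exchange (CuI, NaI, trans-N,N'-dimethylcyclohexane-1,2-diamine, dioxane, 110 °C) would give (3S,5R)-2,5-bis(tert-butyldimethylsilyloxy)-6-[2-iodo-3,5-bis(methoxymethoxy)-4-methylphenyl]-2-methylhept-6-en-3-ol F1. With CuI, 3,4,7,8-tetramethyl-1,10-phenanthroline and Cs2CO3 in toluene at 110 °C this should close to 19, where the route resumes.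

Step 8. Facial discrimination of the hindered α-quaternary aldehyde by the chiral enol borinate may be poor. Addition may also be slow enough for the hydroxy enone to undergo oxa-Michael closure or retro-aldol cleavage. The fallback separates enolate formation from the stereo-determining event and uses a catalytic enantioselective Mukaiyama aldol. It sets out from 8: TMSOTf and Et3N in CH2Cl2 at 0 °C would give {[3-(2-bromo-3,5-bis(methoxymethoxy)-4-methylphenyl)buta-1,3-dien-2-yl]oxy}trimethylsilane F2. Reaction of this diene with 12 in EtCN at −78 °C, with 20 mol % of the N-tosyltryptophan-derived B-butyl-1,3,2-oxazaborolidin-5-one in the enantiomeric form that exposes the Si face, should give (5S)-2-[2-bromo-3,5-bis(methoxymethoxy)-4-methylphenyl]-6-(tert-butyldimethylsilyloxy)-6-methyl-5-(trimethylsilyloxy)hept-1-en-3-one F3. Brief treatment with citric acid in MeOH returns the route to 15.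

Step 3. Base-induced self-condensation and hydrolysis of chloroacetone, protodeboronation of 3, and protonation of the palladium enolate may all outrun C–C bond formation. The fallback installs the three-carbon unit as an alkene and reveals the ketone oxidatively. It sets out from 3: Suzuki–Miyaura allylation with methallyl chloride (Pd(PPh3)4, K2CO3, THF–H2O, 65 °C) would give 1,3-bis(methoxymethoxy)-2-methyl-5-(2-methylprop-2-en-1-yl)benzene F4. Lemieux–Johnson cleavage of its 1,1-disubstituted alkene (OsO4 cat., NaIO4, 2,6-lutidine, dioxane–H2O) should then give ketone 5, where the route resumes.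

Further compounds
F1 | step 11 | (3S,5R)-2,5-bis(tert-butyldimethylsilyloxy)-6-[2-iodo-3,5-bis(methoxymethoxy)-4-methylphenyl]-2-methylhept-6-en-3-ol | C=C(c1cc(OCOC)c(C)c(OCOC)c1I)[C@H](O[Si](C)(C)C(C)(C)C)C[C@H](O)C(C)(C)O[Si](C)(C)C(C)(C)C
F2 | step 8 | {[3-(2-bromo-3,5-bis(methoxymethoxy)-4-methylphenyl)buta-1,3-dien-2-yl]oxy}trimethylsilane | C=C(O[Si](C)(C)C)C(=C)c1cc(OCOC)c(C)c(OCOC)c1Br
F3 | step 8 | (5S)-2-[2-bromo-3,5-bis(methoxymethoxy)-4-methylphenyl]-6-(tert-butyldimethylsilyloxy)-6-methyl-5-(trimethylsilyloxy)hept-1-en-3-one | C=C(c1cc(OCOC)c(C)c(OCOC)c1Br)C(=O)C[C@H](O[Si](C)(C)C)C(C)(C)O[Si](C)(C)C(C)(C)C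
F4 | step 3 | 1,3-bis(methoxymethoxy)-2-methyl-5-(2-methylprop-2-en-1-yl)benzene | C=C(C)Cc1cc(OCOC)c(C)c(OCOC)c1
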